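If every step takes two partners, dividing all charges by one factor and multiplying the time by it leaves every percentage unchanged. So you can compare flasks by charged [starting material] times time, as long as the charges keep their ratio.

| setting | theta | Saturday's | Wednesday's |
|---|---|---|---|
| starting material | 0.50 M | 0.12 M | 0.45 M |
| reagent | 0.225 M | 0.0800 M | 0.225 M |
| temperature | 70 °C | 70 °C | 70 °C |
| remark | run made earlier |  |  |
| time |  | 8.0 h | 2.0 h |

- theta (time / min: target / %, side product / %): 2.00: 2.2, 0; 4.00: 4.2, 1.4; 10.0: 8.5, 1.5; 25.0: 13.6, 6.6

(readings scatter by 0.5 percentage points)

* which one finishes higher in share of target in all that became target or side product ("neither" within 2 percentage points) (Saturday's / Wednesday's / neither)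
* share of target in all that became target or side product, Saturday's
* share of target in all that became target or side product, Wednesday's

- percentages count the starting material that a species holds: one side product counts as two
- the numbers in the tables scatter with a standard deviation of 0.5 percentage points
- a reading or a percentage of target counts all its forms, free or not

Saturday's product of [starting material] and time is 1.07 times Wednesday's, though reagent per starting material is 0.667 against 0.500.

My own reckoning takes side product as target + starting material, so target's loss is pseudo-first-order at a given [starting material]. In the theta run, mean target over 25.0 min reads 8.50% of the starting material charged, and target lost reads 3.30% on the same scale, since side product counts double. That gives target's life, mean target times time over target lost, as a reading of 64.4 min at 0.50 M. In this reckoning it shortens in proportion to charged [starting material].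

Call x the run time over that life: 1.79 for Saturday's, 1.68 for Wednesday's. Replacing the curves by steady making and charged [starting material], the mean surviving fraction f is one minus e to the minus x, over x, and the share is f over two minus f. That gives 30.3% for Saturday's and 32.0% for Wednesday's, a gap of 1.7 percentage points against a margin of 2 points, so I say neither.

The forecast says Saturday's, with 58% (42% to 74%) for Saturday's and 50% (38% to 62%) for Wednesday's, noting for Saturday's that “dilution suppresses dimerisation”.

The flasks give neither: 26.7% for Saturday's, 26.3% for Wednesday's.

    starting material + reagent ⇌ target + by-product (K = 0.467, k = 8.10 × 10⁻⁴ L mol⁻¹ s⁻¹, Ea = 81.0 kJ mol⁻¹, ΔH = −63.0 kJ mol⁻¹)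
    starting material + target → side product (k = 5.90 × 10⁻⁴ L mol⁻¹ s⁻¹, Ea = 92.0 kJ mol⁻¹)
    crystals ⇌ target, rate k3*(cs3 - [target]) while solid is left; crystals form when [target] > cs3 (solubility = 0.140 M, k = 0.00109 s⁻¹)
    (constants at 70 °C)

Now take the neighbour of Wednesday's charged with 1.1 M of starting material, reagent and time held, so 0.205 equiv of reagent. Its x is 4.10, and the same reckoning gives a share of 13.6%. That neighbour ends with target at 1.90% and side product at 33.5%, a share of 5.38%.

The earlier runs and the new flask were generated by integration for an exercise; noise was put on by code.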